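The data come from a simulation on assumed constants.

I stake this comparison on one number: how fast J can form.

in all of them: E 0.10 M

|  | D | Z | temperature | remark | time |
|---|---|---|---|---|---|
| midnight | 0.030 M | 0.5 mol% | 70 °C | run made earlier |  |
| spring | 0.030 M | 0.75 mol% | 92 °C | run made earlier |  |
| birch | 0.0300 M | 1 mol% |  | at 100 °C until 30 min, from then on at 60 °C | 1.0 h |
| ash | 0.0300 M | 1 mol% |  | at 60 °C throughout | 1.0 h |

midnight run (percent of the E charged)

| time / h | Q / % | J / % |
|---|---|---|
| 0.417 | 15.0 | 0.1 |
| 0.667 | 24.8 | 0 |
| 0.833 | 30.9 | 0.4 |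
| 1.33 | 44.9 | 3.0 |
| 2.00 | 56.6 | 4.2 |
| 4.00 | 71.9 | 11.5 |
| 6.00 | 74.2 | 18.9 |

spring run (percent of the E charged)

| time / min | Q / % | J / % |
|---|---|---|
| 4.00 | 12.7 | 0.2 |
| 12.0 | 41.2 | 3.7 |
| 20.0 | 56.8 | 10.6 |
| 30.0 | 63.4 | 18.3 |
| 40.0 | 63.9 | 25.2 |
| 60.0 | 54.9 | 40.3 |
| 80.0 | 42.9 | 55.7 |

(each reading ± 0.5 percentage points)

- which one finishes higher in share of Q in all that became Q or J ("neither" within 2 percentage points) (birch / ash / neither)
- share of Q in all that became Q or J, birch
- share of Q in all that became Q or J, ash

- a reading or a percentage of Q counts all its forms, free or not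

1. In both earlier runs Q shows first and J follows it. Amounts below are fractions of the E charged.

2. The late readings show a straight line. In spring, from 40.0 min to 80.0 min, Q falls from 63.9% to 42.9%, yet J gains a steady 0.00763 /min. Midnight's last two readings give 0.0370 /h. These slopes are readings, and they look zero-order.

3. The 92 °C slope is 12.4 times the 70 °C slope. Stretching that factor geometrically over temperature gives the ceiling rate, the steady gain of J per unit time at the hot stage, 0.0190 /min. At 60 °C the same reckoning gives 0.0118 /h.

4. Now I solve the two ends and join them. At the early end, J barely shows: midnight at 0.833 h reads J 0.4% beside Q 30.9%, a share of 98.7%. At the late end, J follows the ceiling line. Spring's line meets zero at 6.95 min.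

5. Birch is hotter and carries more Z than spring, which already holds 81.7% as Q plus J at 30.0 min. So I count Q plus J in birch as about the whole charge. With spring's delay, J is 0.439. With none, it is 0.571. I take the middle, 0.505, so birch's share is 49.5%. At the 60 °C ceiling rate, I reckon J gains 0.00590 in the cool half of birch.

6. In ash, a whole hour at the ceiling would give J 0.0118. I expect ash to stay on the early end, near midnight's 98.7%.

The forecast says ash, with birch 51% and ash 99%. Its ground is that J “then grows at a nearly constant rate, even as Q falls”. It rests on the same readings as mine, so the nearness of our numbers checks nothing.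

The flask gives ash, with birch 50.5% and ash 99.0%. The gap of 48 percentage points is far wider than the margin. Birch's J stands at 47.9% at 0.500 h and at 48.4% at 1.00 h. Birch's J at the change of temperature, divided by 0.0190 /min, equals 25.2 min at the ceiling rate.

    X ⇌ Q, rate k1*(cs1 - [Q]) while solid is left; crystals form when [Q] > cs1 (solubility = 44.0 mM, k = 1.70 /min)
    E + Z → L + Q (k = 6.11 /M/min, Ea = 53.0 kJ/mol)
    E + L → Q + L, rate k3*[L]*[E] (k = 149 /M/min, Ea = 74.0 kJ/mol)
    L + D → G (k = 0.337 /M/min, Ea = 69.0 kJ/mol)
    Q → J (k = 0.0406 /min, Ea = 122 kJ/mol)
    (constants at 100 °C)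

For the neighbour flask, ash repeated at 75 °C, the ceiling rate carries over as 0.0655 /h, which gives J 0.0655 in 1.0 h. The computed J of that neighbour is 4.84%, less than that reckoned figure, and its share is 93.5%.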